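**Plan**
- Retrosynthesis: the thirteen O–CH3 bonds are cut last (28 ← 27). Ring A of 27 is then cut at the C1–C2 bond (hydroxyl carbon to aryloxy carbon), which unfolds it to the 6-(aryloxymethyl)-4-methoxy-2-pyrone 25, and the pyrone CH2–O ether is cut to pentamer phenol 22 and bromomethylpyrone 24.
- The B–F pentamer is cut at the ring C–O–ring D ether (Ullmann, 19 + 12). The B–C, D–E and E–F ethers are cut to 2,6-disubstituted phenols and unhindered arylboronic acids (Chan–Lam). The phenol oxygens at ring D C2 and ring B C1 come from formyl groups (Baeyer–Villiger).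
- Feature used: ring A is a phloroglucinol whose ether oxygen sits on C2, between the hydroxyl carbons C1 and C3 (third oxygen on C5). Its six carbons therefore map onto a triketide chain with the aryloxy group on the terminal carbon, and that carbon can acylate the chain's ester carbon.
- Forward order: rings B–F are bought as benzenes and joined E–F, D–E, B–C, then C–D. Ring A is the only ring formed (step 14, from the pyrone), and global demethylation ends the route.
- Stereochemistry: the target is achiral and has no stereocentre. The only geometric element, the cis relation of ester and keto chain in the opened pyrone, is inherited from the lactone ring.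

Key step: step 14

Assumption: rings are lettered A to F from the 2,4,6-trihydroxyphenoxy end of the SMILES, and the ring-opened enoate is E by the sequence rules (ester and keto chain cis).

**Route**

Step 1
Reactants: 1 4-bromo-2,6-dimethoxyphenol; 2 (3,4,5-trimethoxyphenyl)boronic acid
Product: 3 5-(4-bromo-2,6-dimethoxyphenoxy)-1,2,3-trimethoxybenzene (EF bromide)
Conditions: Cu(OAc)2 (1 equiv), pyridine, 4 Å MS, CH2Cl2, dry air, rt
Reagents that add atoms: none
Why: Chan–Lam coupling arylates a di-ortho-substituted phenol with an unhindered arylboronic acid at room temperature, where the aryl bromide is inert and 1 cannot self-condense as it would under Ullmann heating.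

Step 2
Reactants: 3 EF bromide
Product: 6 [3,5-dimethoxy-4-(3,4,5-trimethoxyphenoxy)phenyl]boronic acid (EF boronic acid), via EF aryllithium 4 (not isolated), via lithium EF-aryltriisopropoxyborate 5 (not isolated)
Conditions: n-BuLi, THF, −78 °C; B(OiPr)3, −78 °C to rt; 1 M HCl
Reagents that add atoms: triisopropyl borate CC(C)OB(OC(C)C)OC(C)C; water O
Why: Bromine–lithium exchange at −78 °C outruns ortho-lithiation beside the methoxy groups, and borate trapping followed by mild acid hydrolysis is the standard route to arylboronic acids.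

Step 3
Reactants: 7 5-bromo-1,2,3-trimethoxybenzene
Product: 9 6-bromo-2,3,4-trimethoxybenzaldehyde, via racemic aryl chloro(methoxy)methane 8 (not isolated)
Conditions: Cl2CHOMe, TiCl4, CH2Cl2, 0 °C; then ice/H2O
Reagents that add atoms: dichloromethyl methyl ether COC(Cl)Cl; water O
Why: Rieche formylation can only attack the two equivalent ring CH positions of 7, each ortho and para to a methoxy group, so the formyl group should enter between bromine and methoxy, and water hydrolyses the chloro ether to the aldehyde.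

Step 4
Reactants: 9 6-bromo-2,3,4-trimethoxybenzaldehyde
Product: 11 6-bromo-2,3,4-trimethoxyphenol (ring D building block), via 6-bromo-2,3,4-trimethoxyphenyl formate 10 (not isolated)
Conditions: mCPBA, CH2Cl2, 0 °C to rt; then MeOH, Et3N, rt
Reagents that add atoms: 3-chloroperbenzoic acid OOC(=O)c1cccc(Cl)c1
Why: In this Baeyer–Villiger (Dakin-type) oxidation the aryl group, made electron-rich by ortho- and para-methoxy donors, migrates in the Criegee adduct to give the formate, which methanolysis cleaves to the phenol.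

Step 5
Reactants: 11 6-bromo-2,3,4-trimethoxyphenol; 6 EF boronic acid
Product: 12 1-bromo-2-[3,5-dimethoxy-4-(3,4,5-trimethoxyphenoxy)phenoxy]-3,4,5-trimethoxybenzene (DEF bromide)
Conditions: Cu(OAc)2 (1 equiv), pyridine, 4 Å MS, CH2Cl2, dry air, rt
Reagents that add atoms: none
Why: Chan–Lam coupling is known to work for 2,6-disubstituted (including 2,6-dihalo) phenols with unhindered arylboronic acids, and it keeps the ortho bromine that the next ether bond needs.

Step 6
Reactants: 1 4-bromo-2,6-dimethoxyphenol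
Product: 13 2-(benzyloxy)-5-bromo-1,3-dimethoxybenzene
Conditions: BnBr, K2CO3, DMF, rt
Reagents that add atoms: benzyl bromide BrCc1ccccc1
Why: Williamson etherification of the acidic phenol with a reactive benzylic bromide masks the ring C hydroxyl for the lithiation and coupling that follow.

Step 7
Reactants: 13 2-(benzyloxy)-5-bromo-1,3-dimethoxybenzene
Product: 16 [4-(benzyloxy)-3,5-dimethoxyphenyl]boronic acid, via benzyloxy aryllithium 14 (not isolated), via lithium benzyloxyaryltriisopropoxyborate 15 (not isolated)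
Conditions: n-BuLi, THF, −78 °C; B(OiPr)3, −78 °C to rt; 1 M HCl
Reagents that add atoms: triisopropyl borate CC(C)OB(OC(C)C)OC(C)C; water O
Why: Bromine–lithium exchange followed by borate trapping and hydrolysis is the standard arylboronic acid synthesis, and the benzyl ether is stable to the aryllithium at −78 °C.

Step 8
Reactants: 17 syringaldehyde (4-hydroxy-3,5-dimethoxybenzaldehyde); 16 [4-(benzyloxy)-3,5-dimethoxyphenyl]boronic acid
Product: 18 4-[4-(benzyloxy)-3,5-dimethoxyphenoxy]-3,5-dimethoxybenzaldehyde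
Conditions: Cu(OAc)2 (1 equiv), pyridine, 4 Å MS, CH2Cl2, dry air, rt
Reagents that add atoms: none
Why: Chan–Lam coupling tolerates acidic, di-ortho-substituted phenols and a free aldehyde, so the ring B oxygen is arylated while the formyl group stays as the latent ring B hydroxyl.

Step 9
Reactants: 18 4-[4-(benzyloxy)-3,5-dimethoxyphenoxy]-3,5-dimethoxybenzaldehyde
Product: 19 4-(4-hydroxy-3,5-dimethoxyphenoxy)-3,5-dimethoxybenzaldehyde (BC phenol)
Conditions: H2 (1 atm), Pd/C, EtOAc, rt, stopped after one equivalent of H2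
Reagents that add atoms: none
Why: Catalytic hydrogenolysis cleaves the aryl benzyl ether much faster than it reduces the electron-rich aryl aldehyde in ethyl acetate, and the diaryl ether is inert.

Step 10
Reactants: 19 BC phenol; 12 DEF bromide
Product: 20 4-{4-[2-(3,5-dimethoxy-4-(3,4,5-trimethoxyphenoxy)phenoxy)-3,4,5-trimethoxyphenoxy]-3,5-dimethoxyphenoxy}-3,5-dimethoxybenzaldehyde (B–F pentamer aldehyde)
Conditions: CuI (20 mol %), picolinic acid (40 mol %), K3PO4, DMSO, argon, 110 °C
Reagents that add atoms: none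
Why: Ullmann diaryl ether synthesis with the CuI/picolinic acid/K3PO4 system is known to join di-ortho-substituted phenols to ortho-substituted electron-rich aryl bromides, and the aldehyde, which has no α-hydrogen, tolerates the phosphate base.

Step 11
Reactants: 20 B–F pentamer aldehyde
Product: 22 B–F pentamer phenol (3,5-dimethoxy-4-aryloxyphenol terminus on ring B), via pentamer aryl formate 21 (not isolated)
Conditions: mCPBA, CH2Cl2, 0 °C to rt; then MeOH, Et3N, rt
Reagents that add atoms: 3-chloroperbenzoic acid OOC(=O)c1cccc(Cl)c1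
Why: Baeyer–Villiger (Dakin-type) oxidation of a benzaldehyde with a para-aryloxy donor proceeds by aryl migration, as it does for 3,4,5-trimethoxybenzaldehyde, and methanolysis of the formate frees the unhindered ring B phenol.

Step 12
Reactants: 23 4-methoxy-6-methyl-2H-pyran-2-one
Product: 24 6-(bromomethyl)-4-methoxy-2H-pyran-2-one
Conditions: NBS, (PhCO2)2 (cat.), CCl4, reflux
Reagents that add atoms: N-bromosuccinimide O=C1CCC(=O)N1Br
Why: Wohl–Ziegler bromination under radical initiation in a non-polar solvent attacks the 6-methyl group, whose radical is allylic to the pyrone diene, which is the known outcome for this pyrone.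

Step 13
Reactants: 22 B–F pentamer phenol; 24 6-(bromomethyl)-4-methoxy-2H-pyran-2-one
Product: 25 4-methoxy-6-[(B–F pentamer aryloxy)methyl]-2H-pyran-2-one
Conditions: K2CO3, acetone, 50 °C
Reagents that add atoms: none
Why: Williamson etherification of the unhindered phenoxide with the allylic-type bromide proceeds under carbonate conditions that leave the lactone intact, so the hindered A–B ether oxygen is attached by a simple SN2 reaction.

Step 14
Reactants: 25 4-methoxy-6-[(B–F pentamer aryloxy)methyl]-2H-pyran-2-one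
Product: 27 2-(B–F pentamer aryloxy)-5-methoxybenzene-1,3-diol (hexamer with ring A as a 5-methoxyresorcinol), via ring-opened keto ester 26 (not isolated)
Conditions: NaOMe (8 equiv), MeOH/THF, argon, 0 °C to 65 °C; then 1 M HCl
Reagents that add atoms: none
Why: Methoxide adds to the lactone carbonyl of 25 and opens the ring to the methyl (2E)-3-methoxy-5-oxohex-2-enoate 26, in which the ester and the aryloxyacetyl chain stay cis on the enol ether double bond. Under the excess base the α-aryloxy ketone enolises towards the aryloxy-bearing carbon, which attacks the ester carbonyl in a Claisen (Dieckmann-type) condensation, expels methoxide and forms the ring A C1–C2 bond, and tautomerisation of the resulting 2-aryloxy-5-methoxycyclohexene-1,3-dione to the resorcinolate makes the sequence irreversible. The closest known reaction type is the alkoxide opening of triacetic acid lactone methyl ether and the Claisen cyclisation of 3,5-dioxohexanoates to phloroglucinols, with the aryloxy group here further acidifying the terminal carbon. Ring A closes in a 6-(enolendo)-exo-trig mode. No stereocentre is formed. The selectivity needed is C-acylation through the enolate at the aryloxy carbon and not through the more acidic central methylene: that dienolate can only re-close the pyrone by O-acylation or form a four-membered ring, both reversible or unfavourable, exchange of the 4-methoxy group by methoxide is degenerate, and the cis geometry inherited from the pyrone keeps the nucleophilic carbon within reach of the ester.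

Step 15
Reactants: 27 hexamer with ring A as a 5-methoxyresorcinol
Product: 28 CNP0175585.0 (fully hydroxylated hexamer)
Conditions: BBr3 (excess), CH2Cl2, argon, −78 °C to rt; then ice/H2O
Reagents that add atoms: none
Why: BBr3 ether cleavage removes every aryl methyl ether by Lewis acid complexation and bromide attack at the methyl carbon, while the diaryl ether bonds, which offer no sp3 carbon, survive.

**Compound list**

1 | 4-bromo-2,6-dimethoxyphenol | COc1cc(Br)cc(OC)c1O | starting material
2 | (3,4,5-trimethoxyphenyl)boronic acid | COc1cc(B(O)O)cc(OC)c1OC | starting material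
3 | 5-(4-bromo-2,6-dimethoxyphenoxy)-1,2,3-trimethoxybenzene (EF bromide) | COc1cc(Oc2c(OC)cc(Br)cc2OC)cc(OC)c1OC | intermediate
4 | EF aryllithium, [3,5-dimethoxy-4-(3,4,5-trimethoxyphenoxy)phenyl]lithium | [Li]c1cc(OC)c(Oc2cc(OC)c(OC)c(OC)c2)c(OC)c1 | intermediate
5 | lithium [3,5-dimethoxy-4-(3,4,5-trimethoxyphenoxy)phenyl]triisopropoxyborate | [Li+].CC(C)O[B-](OC(C)C)(OC(C)C)c1cc(OC)c(Oc2cc(OC)c(OC)c(OC)c2)c(OC)c1 | intermediate
6 | [3,5-dimethoxy-4-(3,4,5-trimethoxyphenoxy)phenyl]boronic acid (EF boronic acid) | OB(O)c1cc(OC)c(Oc2cc(OC)c(OC)c(OC)c2)c(OC)c1 | intermediate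
7 | 5-bromo-1,2,3-trimethoxybenzene | COc1cc(Br)cc(OC)c1OC | starting material
8 | 1-bromo-2-[chloro(methoxy)methyl]-3,4,5-trimethoxybenzene (racemic) | COC(Cl)c1c(Br)cc(OC)c(OC)c1OC | intermediate
9 | 6-bromo-2,3,4-trimethoxybenzaldehyde | O=Cc1c(Br)cc(OC)c(OC)c1OC | intermediate
10 | 6-bromo-2,3,4-trimethoxyphenyl formate | O=COc1c(Br)cc(OC)c(OC)c1OC | intermediate
11 | 6-bromo-2,3,4-trimethoxyphenol | Oc1c(Br)cc(OC)c(OC)c1OC | intermediate
12 | 1-bromo-2-[3,5-dimethoxy-4-(3,4,5-trimethoxyphenoxy)phenoxy]-3,4,5-trimethoxybenzene (DEF bromide) | COc1cc(Br)c(Oc2cc(OC)c(Oc3cc(OC)c(OC)c(OC)c3)c(OC)c2)c(OC)c1OC | intermediate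
13 | 2-(benzyloxy)-5-bromo-1,3-dimethoxybenzene | COc1cc(Br)cc(OC)c1OCc1ccccc1 | intermediate
14 | [4-(benzyloxy)-3,5-dimethoxyphenyl]lithium | [Li]c1cc(OC)c(OCc2ccccc2)c(OC)c1 | intermediate
15 | lithium [4-(benzyloxy)-3,5-dimethoxyphenyl]triisopropoxyborate | [Li+].CC(C)O[B-](OC(C)C)(OC(C)C)c1cc(OC)c(OCc2ccccc2)c(OC)c1 | intermediate
16 | [4-(benzyloxy)-3,5-dimethoxyphenyl]boronic acid | OB(O)c1cc(OC)c(OCc2ccccc2)c(OC)c1 | intermediate
17 | syringaldehyde (4-hydroxy-3,5-dimethoxybenzaldehyde) | COc1cc(C=O)cc(OC)c1O | starting material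
18 | 4-[4-(benzyloxy)-3,5-dimethoxyphenoxy]-3,5-dimethoxybenzaldehyde | O=Cc1cc(OC)c(Oc2cc(OC)c(OCc3ccccc3)c(OC)c2)c(OC)c1 | intermediate
19 | 4-(4-hydroxy-3,5-dimethoxyphenoxy)-3,5-dimethoxybenzaldehyde (BC phenol) | O=Cc1cc(OC)c(Oc2cc(OC)c(O)c(OC)c2)c(OC)c1 | intermediate
20 | B–F pentamer aldehyde (ring B 4-formyl-2,6-dimethoxyphenoxy terminus) | O=Cc1cc(OC)c(Oc2cc(OC)c(Oc3cc(OC)c(OC)c(OC)c3Oc3cc(OC)c(Oc4cc(OC)c(OC)c(OC)c4)c(OC)c3)c(OC)c2)c(OC)c1 | intermediate
21 | B–F pentamer aryl formate | O=COc1cc(OC)c(Oc2cc(OC)c(Oc3cc(OC)c(OC)c(OC)c3Oc3cc(OC)c(Oc4cc(OC)c(OC)c(OC)c4)c(OC)c3)c(OC)c2)c(OC)c1 | intermediate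
22 | B–F pentamer phenol | Oc1cc(OC)c(Oc2cc(OC)c(Oc3cc(OC)c(OC)c(OC)c3Oc3cc(OC)c(Oc4cc(OC)c(OC)c(OC)c4)c(OC)c3)c(OC)c2)c(OC)c1 | intermediate
23 | 4-methoxy-6-methyl-2H-pyran-2-one | COC1=CC(=O)OC(C)=C1 | starting material
24 | 6-(bromomethyl)-4-methoxy-2H-pyran-2-one | COC1=CC(=O)OC(CBr)=C1 | intermediate
25 | 4-methoxy-6-[(B–F pentamer aryloxy)methyl]-2H-pyran-2-one | COC1=CC(=O)OC(COc2cc(OC)c(Oc3cc(OC)c(Oc4cc(OC)c(OC)c(OC)c4Oc4cc(OC)c(Oc5cc(OC)c(OC)c(OC)c5)c(OC)c4)c(OC)c3)c(OC)c2)=C1 | intermediate
26 | methyl (2E)-3-methoxy-5-oxo-6-(B–F pentamer aryloxy)hex-2-enoate | COC(=O)/C=C(\CC(=O)COc1cc(OC)c(Oc2cc(OC)c(Oc3cc(OC)c(OC)c(OC)c3Oc3cc(OC)c(Oc4cc(OC)c(OC)c(OC)c4)c(OC)c3)c(OC)c2)c(OC)c1)OC | intermediate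
27 | 2-(B–F pentamer aryloxy)-5-methoxybenzene-1,3-diol (hexamer, ring A as 5-methoxyresorcinol) | COc1cc(O)c(Oc2cc(OC)c(Oc3cc(OC)c(Oc4cc(OC)c(OC)c(OC)c4Oc4cc(OC)c(Oc5cc(OC)c(OC)c(OC)c5)c(OC)c4)c(OC)c3)c(OC)c2)c(O)c1 | intermediate
28 | CNP0175585.0 | Oc1cc(O)c(Oc2cc(O)c(Oc3cc(O)c(Oc4cc(O)c(O)c(O)c4Oc4cc(O)c(Oc5cc(O)c(O)c(O)c5)c(O)c4)c(O)c3)c(O)c2)c(O)c1 | target

**Totals**
Total step count: 15.
Longest linear sequence: 9 steps (6, 7, 8, 9, 10, 11, 13, 14, 15).

**Steps most likely to fail**

Step 14. Enolisation towards the aryloxy-bearing carbon may be too slow, so that re-lactonisation, retro-Claisen cleavage of the keto ester by methoxide or intermolecular condensation consume the material before ring A closes. The fallback gives up the ring construction and attaches a preformed ring A. It sets out from pentamer phenol 22 and comes back to the route at target 28. Phenol 22 is converted with Tf2O and pyridine into the pentamer aryl triflate F1. Miyaura borylation (Pd(dppf)Cl2, B2pin2, KOAc, dioxane, 90 °C) should give the pentamer pinacol boronate F2. Oxidative cleavage of the pinacol ester (NaIO4, NH4OAc, acetone/H2O) should give the pentamer boronic acid F3. Chan–Lam coupling of F3 with commercial 2,4,6-trimethoxyphenol (Cu(OAc)2, pyridine, 4 Å MS, CH2Cl2, air) pairs a di-ortho-substituted phenol with an unhindered boronic acid, as in steps 1, 5 and 8, and should give the pentadeca-O-methyl hexamer F4. BBr3 demethylation as in step 15 then gives 28.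

Step 10. Carbon–oxygen bond formation at copper between a di-ortho-substituted phenoxide and an ortho-substituted, electron-rich aryl bromide may be slow, so that hydrodebromination and oxidative degradation of the phenoxide compete. The fallback reverses the polarity of the hindered ether bonds and sets out from DEF bromide 12, coming back at pentamer aldehyde 20. Hydroxylation of 12 (Pd2(dba)3, t-BuXPhos, KOH, dioxane/H2O, 100 °C) should give the DEF phenol F5. Nucleophilic aromatic substitution on 4-fluoro-3,5-dimethoxybenzaldehyde (Cs2CO3, DMSO, 130 °C), activated by the para formyl group, should give the C–F tetramer aldehyde F6. Baeyer–Villiger oxidation with mCPBA should give the tetramer aryl formate F7, and methanolysis the C–F tetramer phenol F8. A second substitution on 4-fluoro-3,5-dimethoxybenzaldehyde under the same conditions gives 20.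

Step 15. Cleavage of thirteen ethers may stop short, and the highly polar, oxidation-prone polyphenol may be lost by air oxidation and adsorption during isolation. The fallback isolates the product in protected form; it sets out from 27 and comes back at 28. After BBr3 treatment the crude polyphenol is acetylated in the same flask (Ac2O, pyridine, DMAP) to the pentadecaacetate F9, which can be purified on silica. Acid-catalysed methanolysis (HCl in MeOH from AcCl, argon, rt) then releases 28 without exposing it to base.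

**Further compounds**

F1 | step 14 | B–F pentamer aryl triflate | O=S(=O)(Oc1cc(OC)c(Oc2cc(OC)c(Oc3cc(OC)c(OC)c(OC)c3Oc3cc(OC)c(Oc4cc(OC)c(OC)c(OC)c4)c(OC)c3)c(OC)c2)c(OC)c1)C(F)(F)F
F2 | step 14 | B–F pentamer pinacol boronate | CC1(C)OB(OC1(C)C)c1cc(OC)c(Oc2cc(OC)c(Oc3cc(OC)c(OC)c(OC)c3Oc3cc(OC)c(Oc4cc(OC)c(OC)c(OC)c4)c(OC)c3)c(OC)c2)c(OC)c1
F3 | step 14 | B–F pentamer boronic acid | OB(O)c1cc(OC)c(Oc2cc(OC)c(Oc3cc(OC)c(OC)c(OC)c3Oc3cc(OC)c(Oc4cc(OC)c(OC)c(OC)c4)c(OC)c3)c(OC)c2)c(OC)c1
F4 | step 14 | pentadeca-O-methyl hexamer (ring A 2,4,6-trimethoxyphenoxy) | COc1cc(OC)c(Oc2cc(OC)c(Oc3cc(OC)c(Oc4cc(OC)c(OC)c(OC)c4Oc4cc(OC)c(Oc5cc(OC)c(OC)c(OC)c5)c(OC)c4)c(OC)c3)c(OC)c2)c(OC)c1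
F5 | step 10 | DEF phenol, 2-[3,5-dimethoxy-4-(3,4,5-trimethoxyphenoxy)phenoxy]-3,4,5-trimethoxyphenol | COc1cc(O)c(Oc2cc(OC)c(Oc3cc(OC)c(OC)c(OC)c3)c(OC)c2)c(OC)c1OC
F6 | step 10 | C–F tetramer aldehyde | O=Cc1cc(OC)c(Oc2cc(OC)c(OC)c(OC)c2Oc2cc(OC)c(Oc3cc(OC)c(OC)c(OC)c3)c(OC)c2)c(OC)c1
F7 | step 10 | C–F tetramer aryl formate | O=COc1cc(OC)c(Oc2cc(OC)c(OC)c(OC)c2Oc2cc(OC)c(Oc3cc(OC)c(OC)c(OC)c3)c(OC)c2)c(OC)c1
F8 | step 10 | C–F tetramer phenol | Oc1cc(OC)c(Oc2cc(OC)c(OC)c(OC)c2Oc2cc(OC)c(Oc3cc(OC)c(OC)c(OC)c3)c(OC)c2)c(OC)c1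
F9 | step 15 | pentadecaacetate of the target | CC(=O)Oc1cc(OC(C)=O)c(Oc2cc(OC(C)=O)c(Oc3cc(OC(C)=O)c(Oc4cc(OC(C)=O)c(OC(C)=O)c(OC(C)=O)c4Oc4cc(OC(C)=O)c(Oc5cc(OC(C)=O)c(OC(C)=O)c(OC(C)=O)c5)c(OC(C)=O)c4)c(OC(C)=O)c3)c(OC(C)=O)c2)c(OC(C)=O)c1
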